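**Plan**

- Retrosynthesis: ring A is opened at O2–C3 (cyclodehydration) and C1–O2 (C–Si oxidation). The side chain is cut at C3–C1′ (thiol ester/boronic acid ketone synthesis) and C4–C4a (Mukaiyama–Michael addition, then re-oxidation). The C5(Cl) atom is then excised from ring B (C5–C6 and C5–C4a), and last C8a–C1 (conjugate addition).
- Enabling feature: in ring B, C5 is a single chlorine-bearing sp2 carbon between the C6 carbonyl and C4a. Removing it leaves a prochiral 2-acetoxy-2-methylcyclopentane-1,3-dione core, so ring B can be grown from a five-membered enol silane by dichlorocarbene insertion.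
- Forward: the cyclopentenedione is desymmetrised by copper-catalysed addition of a silylmethyl Grignard reagent and trapped as the C6=C4a enol silane. Carbene insertion then gives ring B, C4–C3 is added and C4a=C5 restored, the dienyl chain is coupled, and ring A closes last.
- Stereochemistry: C7 and C8a come from the desymmetrising conjugate addition (the chiral copper–diphosphine picks the enantiotopic alkene carbon, attack anti to acetoxy). C8a, α to the C8 ketone, is also the expected thermodynamic epimer. C5′ comes from (R)-2-methylbutanoic acid, and both E alkenes from a stabilised Wittig reaction and a chromium-mediated borylolefination.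

Key step: step 5

Remark: locants C1–C8a on all intermediates are those of the target's isochromene skeleton (C1H2, O2, C3, C4, C4a, C5–Cl, C6=O, C7, C8=O, C8a–H); C1′–C7′ are the side-chain carbons.

Assumption: (R)-2-methylbutanoic acid is bought as the single enantiomer, and the antipode of the ferrocenyl diphosphine that delivers the 7R series (to be assigned on this substrate) is the one meant in step 4.

**Route**

Step 1
Reactants: 1 2-methylcyclopentane-1,3-dione
Product: 2 1-methyl-2,5-dioxocyclopentyl acetate (2-acetoxy-2-methylcyclopentane-1,3-dione)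
Conditions: Pb(OAc)4, AcOH, rt
Reagents that add atoms: lead tetraacetate, CC(=O)O[Pb](OC(C)=O)(OC(C)=O)OC(C)=O
Why: α-Acetoxylation of a 2-alkyl-1,3-dione, in which the enol of 1 is attacked by Pb(OAc)4 at its only enolisable carbon and acetate is transferred to what becomes C7.

Step 2
Reactants: 2 1-methyl-2,5-dioxocyclopentyl acetate
Product: 3 1-methyl-2,5-dioxocyclopent-3-en-1-yl acetate (2-acetoxy-2-methylcyclopent-4-ene-1,3-dione)
Conditions: IBX, DMSO, 75 °C
Reagents that add atoms: none
Why: IBX dehydrogenation of a ketone to an enone; the carbon between the carbonyls is quaternary, so only the CH2–CH2 unit can be desaturated and the mirror-symmetric, prochiral ene-dione results.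

Step 3
Reactants: 4 (chloromethyl)dimethyl(propan-2-yloxy)silane
Product: 5 {[dimethyl(propan-2-yloxy)silyl]methyl}magnesium chloride (solution, titrated)
Conditions: Mg turnings, BrCH2CH2Br (cat.), Et2O, reflux
Reagents that add atoms: magnesium, [Mg]
Why: Grignard formation from a primary α-silyl chloride, the standard entry to this hydroxymethyl anion equivalent.

Step 4
Reactants: 3 1-methyl-2,5-dioxocyclopent-3-en-1-yl acetate; 5 {[dimethyl(propan-2-yloxy)silyl]methyl}magnesium chloride
Product: 7 (1S,4S)-4-{[dimethyl(propan-2-yloxy)silyl]methyl}-1-methyl-5-oxo-2-[(trimethylsilyl)oxy]cyclopent-2-en-1-yl acetate (C7 and C8a as in the target; silylmethyl cis to methyl), via chloromagnesium enolate 6 (not isolated)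
Conditions: CuBr·SMe2 (5 mol %), (R)-1-[(SP)-2-(diphenylphosphino)ferrocenyl]ethyldicyclohexylphosphine (6 mol %), tBuOMe, −78 °C, slow addition of 5; then Me3SiCl, Et3N, DMPU, −78 → 0 °C
Reagents that add atoms: chlorotrimethylsilane, C[Si](C)(C)Cl
Why: Copper-catalysed enantioselective conjugate addition of a Grignard reagent, used as a desymmetrisation: the chiral copper–diphosphine complex selects one of the two enantiotopic alkene carbons while the nucleophile enters anti to the larger acetoxy group (cis to methyl), which together fix C7 and C8a, and silylation of the magnesium enolate gives the enol silane regiospecifically on the C6/C4a side.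

Step 5
Reactants: 7 (1S,4S)-4-{[dimethyl(propan-2-yloxy)silyl]methyl}-1-methyl-5-oxo-2-[(trimethylsilyl)oxy]cyclopent-2-en-1-yl acetate; 8 sodium trichloroacetate
Product: 10 (1R,5S)-3-chloro-5-{[dimethyl(propan-2-yloxy)silyl]methyl}-1-methyl-2,6-dioxocyclohex-3-en-1-yl acetate (ring B with C5–Cl), via siloxydichlorocyclopropane 9 (not isolated)
Conditions: 8 (4 equiv), DME, reflux (85 °C); aqueous work-up
Reagents that add atoms: none
Why: Thermal decarboxylation of 8 releases dichlorocarbene, which adds in a concerted [2+1] manner to the C6=C4a enol silane of 7, the only electron-rich alkene in the molecule, to give the 1-siloxy-6,6-dichlorobicyclo[3.1.0]hexane 9. The endo chloride then ionises with disrotatory cyclopropyl-to-allyl opening of the C6–C4a bond, and loss of Me3SiCl from the 2-chloro-1-siloxyallyl cation leaves C6(=O)–C5(Cl)=C4a. The closest known reaction type is the dihalocarbene ring enlargement of cyclic silyl enol ethers to 2-halocycloalk-2-enones. Ring B is closed not by a cyclisation but by one-carbon enlargement of the five-membered ring: C5–C6 and C5–C4a are made in the cheletropic addition and C4a–C6 is broken in the electrocyclic opening. No stereocentre is created and C7 and C8a are carried through; the base-free carbene source is chosen because C8a–H is α to the C8 ketone. The step needs insertion between C6 and C4a and not between C8 and C8a, and this is secured by the position of the enol silane, fixed in step 4.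

Step 6
Reactants: 11 S-ethyl ethanethioate
Product: 12 tert-butyl{[1-(ethylsulfanyl)ethenyl]oxy}dimethylsilane
Conditions: LiN(iPr)2, THF, −78 °C; tBuMe2SiCl, DMPU, −78 °C → rt
Reagents that add atoms: tert-butylchlorodimethylsilane, CC(C)(C)[Si](C)(C)Cl
Why: Kinetic enolisation of a thiol ester and O-silylation gives the ketene silyl thioacetal, a standard Mukaiyama donor.

Step 7
Reactants: 10 (1R,5S)-3-chloro-5-{[dimethyl(propan-2-yloxy)silyl]methyl}-1-methyl-2,6-dioxocyclohex-3-en-1-yl acetate; 12 tert-butyl{[1-(ethylsulfanyl)ethenyl]oxy}dimethylsilane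
Product: 13 S-ethyl 2-[(1S,4S,6S)-4-(acetyloxy)-3-[(tert-butyldimethylsilyl)oxy]-2-chloro-6-{[dimethyl(propan-2-yloxy)silyl]methyl}-4-methyl-5-oxocyclohex-2-en-1-yl]ethanethioate (C4a–CH2COSEt, C5(Cl)=C6–OSi; C4a substituent trans to the C8a substituent, provisional and of no consequence)
Conditions: tBuMe2SiOTf (10 mol %), CH2Cl2, −78 °C; Et3N quench
Reagents that add atoms: none
Why: Mukaiyama–Michael addition with silyl transfer, in which the ketene silyl thioacetal attacks C4a of the activated 2-chloroenone anti to the C8a substituent and the silyl group ends on the C6 oxygen, so that the C5=C6 enol ether is formed regiospecifically; a two-carbon donor is used because an enol silane of the complete dienyl ketone would be a 2-siloxydiene and would be expected to add to the chloroenone in a [4+2] sense.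

Step 8
Reactants: 13 S-ethyl 2-[(1S,4S,6S)-4-(acetyloxy)-3-[(tert-butyldimethylsilyl)oxy]-2-chloro-6-{[dimethyl(propan-2-yloxy)silyl]methyl}-4-methyl-5-oxocyclohex-2-en-1-yl]ethanethioate
Product: 14 S-ethyl 2-[(4R,6S)-4-(acetyloxy)-2-chloro-6-{[dimethyl(propan-2-yloxy)silyl]methyl}-4-methyl-3,5-dioxocyclohex-1-en-1-yl]ethanethioate
Conditions: Pd(OAc)2 (1.1 equiv), MeCN, rt → 40 °C
Reagents that add atoms: none
Why: Ito–Saegusa oxidation, in which Pd(OAc)2 turns the silyl enol ether into a palladium enolate at C5 whose only β-hydrogen is C4a–H, so β-hydride elimination restores C4a=C5 with chlorine still on C5.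

Step 9
Reactants: 15 (R)-2-methylbutanoic acid
Product: 16 (R)-2-methylbutan-1-ol
Conditions: LiAlH4, Et2O, 0 °C → rt
Reagents that add atoms: none
Why: Hydride reduction of a carboxylic acid to the primary alcohol, which does not touch the stereocentre.

Step 10
Reactants: 16 (R)-2-methylbutan-1-ol
Product: 18 (2E,4R)-2,4-dimethylhex-2-enal, via (R)-2-methylbutanal 17 (not isolated)
Conditions: Dess–Martin periodinane, NaHCO3, ClCH2CH2Cl, 0 °C → rt; then Ph3P=C(CH3)CHO, 70 °C
Reagents that add atoms: 2-(triphenylphosphoranylidene)propanal, CC(C=O)=P(c1ccccc1)(c1ccccc1)c1ccccc1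
Why: Dess–Martin oxidation followed in the same flask by a Wittig reaction with a stabilised ylide, so that the configurationally labile α-branched aldehyde is never isolated and the trisubstituted alkene is formed E.

Step 11
Reactants: 18 (2E,4R)-2,4-dimethylhex-2-enal
Product: 19 2-[(1E,3E,5R)-3,5-dimethylhepta-1,3-dien-1-yl]-4,4,5,5-tetramethyl-1,3,2-dioxaborolane
Conditions: CrCl2, LiI, Cl2CHBpin, THF, rt
Reagents that add atoms: 2-(dichloromethyl)-4,4,5,5-tetramethyl-1,3,2-dioxaborolane, ClC(Cl)B1OC(C)(C)C(C)(C)O1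
Why: Chromium-mediated borylolefination of an aldehyde (Takai-type gem-dichromium reagent), which gives the E alkenylboronate and leaves the existing alkene and the stereocentre untouched.

Step 12
Reactants: 19 2-[(1E,3E,5R)-3,5-dimethylhepta-1,3-dien-1-yl]-4,4,5,5-tetramethyl-1,3,2-dioxaborolane
Product: 20 [(1E,3E,5R)-3,5-dimethylhepta-1,3-dien-1-yl]boronic acid (used fresh)
Conditions: NaIO4, NH4OAc, acetone/H2O, rt
Reagents that add atoms: water, O
Why: Oxidative deprotection of a pinacol boronate, in which periodate consumes the pinacol released by hydrolysis and leaves the boronic acid.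

Step 13
Reactants: 14 S-ethyl 2-[(4R,6S)-4-(acetyloxy)-2-chloro-6-{[dimethyl(propan-2-yloxy)silyl]methyl}-4-methyl-3,5-dioxocyclohex-1-en-1-yl]ethanethioate; 20 [(1E,3E,5R)-3,5-dimethylhepta-1,3-dien-1-yl]boronic acid
Product: 21 (1R,5S)-3-chloro-4-[(3E,5E,7R)-5,7-dimethyl-2-oxonona-3,5-dien-1-yl]-5-{[dimethyl(propan-2-yloxy)silyl]methyl}-1-methyl-2,6-dioxocyclohex-3-en-1-yl acetate
Conditions: Pd2(dba)3 (2.5 mol %), tri(2-furyl)phosphine (15 mol %), copper thiophene-2-carboxylate CuO2CC4H3S (1.5 equiv), THF, 45 °C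
Reagents that add atoms: none
Why: Liebeskind–Srogl ketone synthesis, in which zerovalent palladium inserts into the C–S bond of the thiol ester, the copper carboxylate scavenges the thiolate and activates the boronic acid, and reductive elimination forms C3–C1′ with retention of alkene geometry under base-free conditions that spare the acidic C4–H2 and C8a–H.

Step 14
Reactants: 21 (1R,5S)-3-chloro-4-[(3E,5E,7R)-5,7-dimethyl-2-oxonona-3,5-dien-1-yl]-5-{[dimethyl(propan-2-yloxy)silyl]methyl}-1-methyl-2,6-dioxocyclohex-3-en-1-yl acetate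
Product: 22 (1R,5R)-3-chloro-4-[(3E,5E,7R)-5,7-dimethyl-2-oxonona-3,5-dien-1-yl]-5-(hydroxymethyl)-1-methyl-2,6-dioxocyclohex-3-en-1-yl acetate (may exist partly as its cyclic hemiketal; used crude)
Conditions: 30% aq. H2O2, KHF2, DMF, rt → 40 °C
Reagents that add atoms: hydrogen peroxide, OO
Why: Tamao oxidation, in which fluoride-activated silicon accepts peroxide and the CH2 group migrates from silicon to oxygen, turning C1–Si into C1–OH without base so that peroxide anion does not attack the dione or the dienone.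

Step 15
Reactants: 22 (1R,5R)-3-chloro-4-[(3E,5E,7R)-5,7-dimethyl-2-oxonona-3,5-dien-1-yl]-5-(hydroxymethyl)-1-methyl-2,6-dioxocyclohex-3-en-1-yl acetate
Product: 24 (7R,8aR)-5-chloro-3-[(1E,3E,5R)-3,5-dimethylhepta-1,3-dien-1-yl]-7-methyl-6,8-dioxo-6,7,8,8a-tetrahydro-1H-isochromen-7-yl acetate (CNP0108998.1), via cyclic hemiketal 23 (not isolated)
Conditions: PPTS (10 mol %), 4 Å molecular sieves, CH2Cl2, rt
Reagents that add atoms: none
Why: Acid-catalysed hemiketalisation (6-exo-trig attack of the C1 hydroxyl on the C3 ketone) and dehydration to the cyclic enol ether, driven by conjugation of O2–C3=C4 with the C4a=C5–C6=O chloroenone; C8a, α to the C8 ketone, is expected to stay in (or relax to) the installed configuration, which places C1 and the C7 methyl equatorial and the acetoxy group axial.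

**Compound list**

1 | 2-methylcyclopentane-1,3-dione | CC1C(=O)CCC1=O | starting material
2 | 1-methyl-2,5-dioxocyclopentyl acetate | CC(=O)OC1(C)C(=O)CCC1=O | intermediate
3 | 1-methyl-2,5-dioxocyclopent-3-en-1-yl acetate | CC(=O)OC1(C)C(=O)C=CC1=O | intermediate
4 | (chloromethyl)dimethyl(propan-2-yloxy)silane | CC(C)O[Si](C)(C)CCl | starting material
5 | {[dimethyl(propan-2-yloxy)silyl]methyl}magnesium chloride | CC(C)O[Si](C)(C)C[Mg]Cl | intermediate
6 | chloromagnesium enolate of the 1,4-adduct (O–MgCl on C6, C6=C4a) | C1=C(O[Mg]Cl)[C@](C)(OC(C)=O)C(=O)[C@H]1C[Si](C)(C)OC(C)C | intermediate (not isolated)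
7 | (1S,4S)-4-{[dimethyl(propan-2-yloxy)silyl]methyl}-1-methyl-5-oxo-2-[(trimethylsilyl)oxy]cyclopent-2-en-1-yl acetate | C1=C(O[Si](C)(C)C)[C@](C)(OC(C)=O)C(=O)[C@H]1C[Si](C)(C)OC(C)C | intermediate
8 | sodium trichloroacetate | [Na+].[O-]C(=O)C(Cl)(Cl)Cl | starting material
9 | 6,6-dichloro-4-{[dimethyl(propan-2-yloxy)silyl]methyl}-2-methyl-3-oxo-1-[(trimethylsilyl)oxy]bicyclo[3.1.0]hexan-2-yl acetate (C7 and C8a as in 7) | C[Si](C)(C)OC12C(Cl)(Cl)C1[C@H](C[Si](C)(C)OC(C)C)C(=O)[C@@]2(C)OC(C)=O | intermediate (not isolated)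
10 | (1R,5S)-3-chloro-5-{[dimethyl(propan-2-yloxy)silyl]methyl}-1-methyl-2,6-dioxocyclohex-3-en-1-yl acetate | C1=C(Cl)C(=O)[C@](C)(OC(C)=O)C(=O)[C@H]1C[Si](C)(C)OC(C)C | intermediate
11 | S-ethyl ethanethioate | CC(=O)SCC | starting material
12 | tert-butyl{[1-(ethylsulfanyl)ethenyl]oxy}dimethylsilane | C=C(SCC)O[Si](C)(C)C(C)(C)C | intermediate
13 | S-ethyl 2-[(1S,4S,6S)-4-(acetyloxy)-3-[(tert-butyldimethylsilyl)oxy]-2-chloro-6-{[dimethyl(propan-2-yloxy)silyl]methyl}-4-methyl-5-oxocyclohex-2-en-1-yl]ethanethioate | CCSC(=O)C[C@@H]1C(Cl)=C(O[Si](C)(C)C(C)(C)C)[C@](C)(OC(C)=O)C(=O)[C@H]1C[Si](C)(C)OC(C)C | intermediate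
14 | S-ethyl 2-[(4R,6S)-4-(acetyloxy)-2-chloro-6-{[dimethyl(propan-2-yloxy)silyl]methyl}-4-methyl-3,5-dioxocyclohex-1-en-1-yl]ethanethioate | CCSC(=O)CC1=C(Cl)C(=O)[C@](C)(OC(C)=O)C(=O)[C@H]1C[Si](C)(C)OC(C)C | intermediate
15 | (R)-2-methylbutanoic acid | CC[C@@H](C)C(O)=O | starting material
16 | (R)-2-methylbutan-1-ol | CC[C@@H](C)CO | intermediate
17 | (R)-2-methylbutanal | CC[C@@H](C)C=O | intermediate (not isolated)
18 | (2E,4R)-2,4-dimethylhex-2-enal | CC[C@@H](C)/C=C(C)/C=O | intermediate
19 | 2-[(1E,3E,5R)-3,5-dimethylhepta-1,3-dien-1-yl]-4,4,5,5-tetramethyl-1,3,2-dioxaborolane | CC[C@@H](C)/C=C(C)/C=C/B1OC(C)(C)C(C)(C)O1 | intermediate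
20 | [(1E,3E,5R)-3,5-dimethylhepta-1,3-dien-1-yl]boronic acid | CC[C@@H](C)/C=C(C)/C=C/B(O)O | intermediate
21 | (1R,5S)-3-chloro-4-[(3E,5E,7R)-5,7-dimethyl-2-oxonona-3,5-dien-1-yl]-5-{[dimethyl(propan-2-yloxy)silyl]methyl}-1-methyl-2,6-dioxocyclohex-3-en-1-yl acetate | CC[C@@H](C)/C=C(C)/C=C/C(=O)CC1=C(Cl)C(=O)[C@](C)(OC(C)=O)C(=O)[C@H]1C[Si](C)(C)OC(C)C | intermediate
22 | (1R,5R)-3-chloro-4-[(3E,5E,7R)-5,7-dimethyl-2-oxonona-3,5-dien-1-yl]-5-(hydroxymethyl)-1-methyl-2,6-dioxocyclohex-3-en-1-yl acetate | CC[C@@H](C)/C=C(C)/C=C/C(=O)CC1=C(Cl)C(=O)[C@](C)(OC(C)=O)C(=O)[C@H]1CO | intermediate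
23 | (7R,8aR)-5-chloro-3-[(1E,3E,5R)-3,5-dimethylhepta-1,3-dien-1-yl]-3-hydroxy-7-methyl-6,8-dioxo-3,4,6,7,8,8a-hexahydro-1H-isochromen-7-yl acetate (both C3 epimers) | CC[C@@H](C)/C=C(C)/C=C/C1(O)CC2=C(Cl)C(=O)[C@](C)(OC(C)=O)C(=O)[C@H]2CO1 | intermediate (not isolated)
24 | (7R,8aR)-5-chloro-3-[(1E,3E,5R)-3,5-dimethylhepta-1,3-dien-1-yl]-7-methyl-6,8-dioxo-6,7,8,8a-tetrahydro-1H-isochromen-7-yl acetate | CC[C@@H](C)/C=C(C)/C=C/C1=CC2=C(Cl)C(=O)[C@](C)(OC(C)=O)C(=O)[C@H]2CO1 | target

**Step count and risks**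

Total step count: 15. Longest linear sequence: 9 steps (1 → 24 through steps 1, 2, 4, 5, 7, 8, 13, 14, 15).

Step 14 (C–Si oxidation on the fully assembled ketone 21). What may go wrong: peroxide may attack the non-enolisable 2-acetoxy-1,3-dione (ring cleavage) or the dienone, and the new C1 hydroxyl, β to the C8 ketone and next to the acidic C8a–H, may be eliminated before the C3 ketone captures it. Fallback: move the oxidation to the earlier, more robust stage, before any diene is present. It sets out from 10. Treatment with mCPBA and KHF2 in DMF should give (1R,5R)-3-chloro-5-(hydroxymethyl)-1-methyl-2,6-dioxocyclohex-3-en-1-yl acetate F1. An excess of 12 with catalytic tBuMe2SiOTf should silylate the hydroxyl and carry out the Mukaiyama–Michael addition in one operation, giving the bis-silylated adduct S-ethyl 2-[4-acetoxy-3-(tert-butyldimethylsilyloxy)-6-(tert-butyldimethylsilyloxymethyl)-2-chloro-4-methyl-5-oxocyclohex-2-en-1-yl]ethanethioate F2. Pd(OAc)2 as in step 8 should give the enone S-ethyl 2-[4-acetoxy-6-(tert-butyldimethylsilyloxymethyl)-2-chloro-4-methyl-3,5-dioxocyclohex-1-en-1-yl]ethanethioate F3. Coupling with 20 as in step 13 should give the C1 tert-butyldimethylsilyl ether of the dienyl ketone F4, and HF·pyridine in THF should free the primary alcohol, so the route is rejoined at 22.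

Step 4 (desymmetrising conjugate addition). What may go wrong: weak facial discrimination between the acetoxy and methyl faces, or weak selection between the enantiotopic alkene carbons. Either erodes the enantiomeric purity at C7 once C8a can equilibrate; direct 1,2-addition of the Grignard reagent to a ketone may also compete. Fallback: set C7 by a desymmetrising ketone reduction and add the silylmethyl group under substrate control with C8 held as a protected carbinol through the carbene step. It sets out from 2. CBS reduction ((S)-2-methyl-CBS-oxazaborolidine, BH3·SMe2) of one enantiotopic carbonyl should give (1R,2R)-2-hydroxy-1-methyl-5-oxocyclopentyl acetate F5 (hydroxyl cis to acetoxy; a minor diastereomer can be removed here). 4-Methoxybenzyl trichloroacetimidate with catalytic acid should give the ether (1R,2R)-2-[(4-methoxybenzyl)oxy]-1-methyl-5-oxocyclopentyl acetate F6. IBX with 4-methoxypyridine N-oxide in DMSO at room temperature should give the enone 5-[(4-methoxybenzyl)oxy]-1-methyl-2-oxocyclopent-3-en-1-yl acetate F7. CuI-catalysed addition of 5 with Me3SiCl, trans to the neighbouring ether, should give the enol silane 4-{[dimethyl(propan-2-yloxy)silyl]methyl}-5-[(4-methoxybenzyl)oxy]-1-methyl-2-[(trimethylsilyl)oxy]cyclopent-2-en-1-yl acetate F8. Reagent 8 in refluxing DME should perform the same carbene ring enlargement to 3-chloro-5-{[dimethyl(propan-2-yloxy)silyl]methyl}-6-[(4-methoxybenzyl)oxy]-1-methyl-2-oxocyclohex-3-en-1-yl acetate F9. DDQ in wet CH2Cl2 should give the alcohol 3-chloro-5-{[dimethyl(propan-2-yloxy)silyl]methyl}-6-hydroxy-1-methyl-2-oxocyclohex-3-en-1-yl acetate F10, and Dess–Martin oxidation of the C8 carbinol returns to the route at 10.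

Step 8 (re-oxidation of the chloro enol ether). What may go wrong: palladation of the hindered, electron-poor 2-chloro silyl enol ether may be slow, so that protodesilylation to the saturated α-chloro ketone takes over and the regiochemical information is lost. Fallback: selenoxide elimination in place of β-hydride elimination. It sets out from 13. PhSeCl in CH2Cl2 at −78 °C should attack C5 anti to the C4a substituent and give S-ethyl 2-[4-acetoxy-2-chloro-6-{[dimethyl(propan-2-yloxy)silyl]methyl}-4-methyl-3,5-dioxo-2-(phenylselanyl)cyclohexyl]ethanethioate F11. Oxidation with H2O2 and pyridine at 0 °C should trigger syn elimination through C4a–H, the only β-hydrogen, and the route is rejoined at 14.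

**Further compounds**

F1 | step 14 | (1R,5R)-3-chloro-5-(hydroxymethyl)-1-methyl-2,6-dioxocyclohex-3-en-1-yl acetate | C1=C(Cl)C(=O)[C@](C)(OC(C)=O)C(=O)[C@H]1CO
F2 | step 14 | S-ethyl 2-[4-acetoxy-3-(tert-butyldimethylsilyloxy)-6-(tert-butyldimethylsilyloxymethyl)-2-chloro-4-methyl-5-oxocyclohex-2-en-1-yl]ethanethioate (configured as 13) | CCSC(=O)C[C@@H]1C(Cl)=C(O[Si](C)(C)C(C)(C)C)[C@](C)(OC(C)=O)C(=O)[C@H]1CO[Si](C)(C)C(C)(C)C
F3 | step 14 | S-ethyl 2-[4-acetoxy-6-(tert-butyldimethylsilyloxymethyl)-2-chloro-4-methyl-3,5-dioxocyclohex-1-en-1-yl]ethanethioate (C7 and C8a as in 14) | CCSC(=O)CC1=C(Cl)C(=O)[C@](C)(OC(C)=O)C(=O)[C@H]1CO[Si](C)(C)C(C)(C)C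
F4 | step 14 | C1 tert-butyldimethylsilyl ether of 22 | CC[C@@H](C)/C=C(C)/C=C/C(=O)CC1=C(Cl)C(=O)[C@](C)(OC(C)=O)C(=O)[C@H]1CO[Si](C)(C)C(C)(C)C
F5 | step 4 | (1R,2R)-2-hydroxy-1-methyl-5-oxocyclopentyl acetate | CC(=O)O[C@@]1(C)C(=O)CC[C@H]1O
F6 | step 4 | (1R,2R)-2-[(4-methoxybenzyl)oxy]-1-methyl-5-oxocyclopentyl acetate | CC(=O)O[C@@]1(C)C(=O)CC[C@H]1OCc1ccc(OC)cc1
F7 | step 4 | 5-[(4-methoxybenzyl)oxy]-1-methyl-2-oxocyclopent-3-en-1-yl acetate (configured as F6) | CC(=O)O[C@@]1(C)C(=O)C=C[C@H]1OCc1ccc(OC)cc1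
F8 | step 4 | 4-{[dimethyl(propan-2-yloxy)silyl]methyl}-5-[(4-methoxybenzyl)oxy]-1-methyl-2-[(trimethylsilyl)oxy]cyclopent-2-en-1-yl acetate (silylmethyl trans to the ether, cis to methyl) | CC(=O)O[C@@]1(C)C(O[Si](C)(C)C)=C[C@H](C[Si](C)(C)OC(C)C)[C@H]1OCc1ccc(OC)cc1
F9 | step 4 | 3-chloro-5-{[dimethyl(propan-2-yloxy)silyl]methyl}-6-[(4-methoxybenzyl)oxy]-1-methyl-2-oxocyclohex-3-en-1-yl acetate (configured as F8) | CC(=O)O[C@@]1(C)C(=O)C(Cl)=C[C@H](C[Si](C)(C)OC(C)C)[C@H]1OCc1ccc(OC)cc1
F10 | step 4 | 3-chloro-5-{[dimethyl(propan-2-yloxy)silyl]methyl}-6-hydroxy-1-methyl-2-oxocyclohex-3-en-1-yl acetate (configured as F8) | CC(=O)O[C@@]1(C)C(=O)C(Cl)=C[C@H](C[Si](C)(C)OC(C)C)[C@H]1O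
F11 | step 8 | S-ethyl 2-[4-acetoxy-2-chloro-6-{[dimethyl(propan-2-yloxy)silyl]methyl}-4-methyl-3,5-dioxo-2-(phenylselanyl)cyclohexyl]ethanethioate (C4a, C7, C8a as in 13) | CCSC(=O)C[C@@H]1C(Cl)([Se]c2ccccc2)C(=O)[C@](C)(OC(C)=O)C(=O)[C@H]1C[Si](C)(C)OC(C)C
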